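The dihydropyran ring of the chroman (O1–C2–C3–C4–C4a–C8a) is opened into three pieces: 2,4-diformylphloroglucinol, isovaleraldehyde and a spirocyclic vinyl sulfide. In one operation a Knoevenagel condensation makes the aryl–C4 bond and an ortho-quinone methide, whose oxa-[4+2] addition to the cyclopentene C2=C3 closes the pyran ring, makes O1–C2 and C4–C3 and sets C2, C3 and C4. The step exploits the phenol oxygen and the benzylic carbon as the ends of a 1-oxadiene. A phenylthio group on C2, which lies between the quaternary C3 and the spiro carbon, directs the oxygen there and is then removed. The dienophile, a 1-phenylthio-2-methylcyclopentene spiro-fused to the menthene ring, comes from (+)-menthone.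

Key step: step 7

Remark: ester 2 is used as the racemate, since its stereocentre becomes trigonal in step 3; compounds 1, 2 and 10 are taken as catalogue compounds. Terpene atoms are numbered as in spiro[4.5]decane (C1–C4 cyclopentane, C5 spiro, C6–C10 cyclohexane), and the new ring as in chroman.

Step 1
Reactants: 1 (+)-menthone; 2 methyl 4-bromo-2-methylbutanoate
Product: 3 methyl 2-methyl-4-[(1R,3R,6S)-6-methyl-2-oxo-3-(propan-2-yl)cyclohexyl]butanoate
Conditions: LiN(iPr)2, THF, –78 °C; then 2, DMPU, Bu4NI (10 mol %), –78 → 23 °C
Reagents that add atoms: none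
Why: Kinetic deprotonation of menthone occurs at the CH2 α-carbon remote from the isopropyl group, and SN2 alkylation of this ketone enolate should place the chain equatorial, trans to the neighbouring methyl (a centre that is re-set in step 2).

Step 2
Reactants: 3 keto ester
Product: 4 (5S,10S)-2,10-dimethyl-7-(propan-2-yl)spiro[4.5]decane-1,6-dione
Conditions: LiN(SiMe3)2 (2.2 equiv), THF, –78 → 0 °C
Reagents that add atoms: none
Why: Intramolecular Claisen-type C-acylation (5-exo-trig) of the ketone enolate is expected, since only the enolate on the chain-bearing carbon can close; the ester carbon should attack anti to the pseudoaxial C10 methyl, so that C1 ends trans and C4 cis to it, and the second equivalent of base stores the product as its C2 enolate against retro-Claisen opening.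

Step 3
Reactants: 4 spiro diketone
Product: 5 (5S,10S)-2,10-dimethyl-6-oxo-7-(propan-2-yl)spiro[4.5]dec-1-en-1-yl trifluoromethanesulfonate
Conditions: KN(SiMe3)2 (1.05 equiv), THF, –78 °C; then PhNTf2, –78 → 0 °C
Reagents that add atoms: N-phenylbis(trifluoromethanesulfonimide), O=S(=O)(N(c1ccccc1)S(=O)(=O)C(F)(F)F)C(F)(F)F
Why: Enol triflate formation: the cyclopentanone α-CH (C2) should be deprotonated far faster than the isopropyl-flanked C7–H of the cyclohexanone, C5 carries no hydrogen, and O-sulfonylation of the enolate fixes the C1=C2 alkene.

Step 4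
Reactants: 5 enol triflate
Product: 6 (5R,10S)-2,10-dimethyl-1-(phenylsulfanyl)-7-(propan-2-yl)spiro[4.5]dec-1-en-6-one
Conditions: PhSH, Pd2(dba)3 (2.5 mol %), Xantphos (5 mol %), iPr2NEt, 1,4-dioxane, 100 °C
Reagents that add atoms: thiophenol, Sc1ccccc1
Why: Palladium-catalysed C–S cross-coupling of an enol triflate with a thiol should replace OTf by SPh without moving the alkene; the hindered C6 ketone is a spectator.

Step 5
Reactants: 6 keto vinyl sulfide
Product: 7 (5R,10S)-2,10-dimethyl-1-(phenylsulfanyl)-7-(propan-2-yl)spiro[4.5]deca-1,6-dien-6-yl trifluoromethanesulfonate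
Conditions: KN(SiMe3)2 (1.5 equiv), THF, –78 → 0 °C; then PhNTf2, 0 → 23 °C
Reagents that add atoms: N-phenylbis(trifluoromethanesulfonimide), O=S(=O)(N(c1ccccc1)S(=O)(=O)C(F)(F)F)C(F)(F)F
Why: Enol triflate formation: the only α-hydrogen of the C6 ketone is at C7, so enolisation and O-sulfonylation can only give the C6=C7 enol triflate.

Step 6
Reactants: 7 dienyl triflate
Product: 8 (5R,10S)-2,10-dimethyl-1-(phenylsulfanyl)-7-(propan-2-yl)spiro[4.5]deca-1,6-diene
Conditions: Pd(OAc)2 (5 mol %), PPh3 (10 mol %), HCO2H, Bu3N, DMF, 60 °C
Reagents that add atoms: none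
Why: Palladium-catalysed formate reduction of an enol triflate (hydride from formate, loss of CO2) should turn C6–OTf into C6–H and leave the trisubstituted C6=C7 alkene where the enol was.

Step 7
Reactants: 8 spiro vinyl sulfide; 9 3-methylbutanal; 10 2,4,6-trihydroxybenzene-1,3-dicarbaldehyde
Product: 12 phenylthio ketal of the target skeleton (SPh in place of H on the O-bearing ring-fusion carbon), via ortho-quinone methide 11 (not isolated)
Conditions: 9 (2 equiv), 10 (1.5 equiv), ethylenediammonium diacetate (20 mol %), anhydrous MgSO4, MeCN, 60 °C
Reagents that add atoms: none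
Why: The ammonium acetate should catalyse Knoevenagel condensation of 9 at the only unsubstituted ring carbon of 10, and loss of water gives the E-configured ortho-quinone methide 11, a 1-oxadiene that adds to the electron-rich vinyl sulfide in an inverse-demand oxa-[4+2] reaction, the methide carbon bonding to the sulfur-free, methyl-bearing alkene carbon and the carbonyl oxygen to the sulfur-bearing one, because sulfur stabilises the positive charge that builds up there. The closest known reaction type is the domino Knoevenagel/hetero-Diels–Alder reaction of 1,3-dicarbonyl-type carbon acids, aldehydes and enol ethers or vinyl sulfides, which is also how formyl-phloroglucinol terpene adducts are assembled from alkenes. The dihydropyran ring is closed by this [4+2] cycloaddition; in its stepwise limit it is a conjugate addition followed by 6-exo-trig attack of the phenoxide on the thionium ion, which cannot escape by proton loss since both neighbours of that carbon are quaternary. C2 and C3 are set by facial selection: the diene should approach the cyclopentene face that carries the flat vinylic C6–H of the spiro ring and not the face shielded by the sp3 C10 with its methyl and ring methylene, and the suprafacial addition makes the ring fusion cis. C4 is set by the transition-state topology, the isobutyl group of the E-methide ending cis to the angular methyl when the bulky spirocycle points away from the diene and sulfur sits under it. The step needs chemoselectivity for the vinyl sulfide over the trisubstituted C6=C7 alkene and the regiochemistry just described, both of which follow from the sulfur donor; arene regiochemistry is no issue because 10 is symmetric.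

Step 8
Reactants: 12 phenylthio ketal
Product: 13 target
Conditions: Bu3SnH (3 equiv), AIBN (0.2 equiv), toluene, 100 °C
Reagents that add atoms: none
Why: Radical-chain desulfurisation: the stannyl radical abstracts SPh to give a tertiary α-aryloxy radical, and hydrogen transfer on the convex face should keep the cis ring fusion (overall retention at C2); aldehydes, phenols and the alkene are inert to these conditions.

Compound list
1 | (+)-menthone, (2R,5S)-5-methyl-2-(propan-2-yl)cyclohexan-1-one | C[C@H]1CC[C@H](C(C)C)C(=O)C1 | starting material
2 | methyl 4-bromo-2-methylbutanoate (racemic) | COC(=O)C(C)CCBr | starting material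
3 | methyl 2-methyl-4-[(1R,3R,6S)-6-methyl-2-oxo-3-(propan-2-yl)cyclohexyl]butanoate (both epimers at the ester α-carbon) | COC(=O)C(C)CC[C@H]1C(=O)[C@@H](C(C)C)CC[C@@H]1C | intermediate
4 | (5S,10S)-2,10-dimethyl-7-(propan-2-yl)spiro[4.5]decane-1,6-dione (C1 trans to the C10 methyl; epimers at C2 and C7) | O=C2C(C)CC[C@@]21C(=O)C(C(C)C)CC[C@@H]1C | intermediate
5 | (5S,10S)-2,10-dimethyl-6-oxo-7-(propan-2-yl)spiro[4.5]dec-1-en-1-yl trifluoromethanesulfonate (C7 epimers) | CC1=C(OS(=O)(=O)C(F)(F)F)[C@@]2(CC1)C(=O)C(C(C)C)CC[C@@H]2C | intermediate
6 | (5R,10S)-2,10-dimethyl-1-(phenylsulfanyl)-7-(propan-2-yl)spiro[4.5]dec-1-en-6-one (C7 epimers) | CC1=C(Sc3ccccc3)[C@@]2(CC1)C(=O)C(C(C)C)CC[C@@H]2C | intermediate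
7 | (5R,10S)-2,10-dimethyl-1-(phenylsulfanyl)-7-(propan-2-yl)spiro[4.5]deca-1,6-dien-6-yl trifluoromethanesulfonate | CC1=C(Sc3ccccc3)[C@@]2(CC1)C(OS(=O)(=O)C(F)(F)F)=C(C(C)C)CC[C@@H]2C | intermediate
8 | (5R,10S)-2,10-dimethyl-1-(phenylsulfanyl)-7-(propan-2-yl)spiro[4.5]deca-1,6-diene | CC1=C(Sc3ccccc3)[C@@]2(CC1)C=C(C(C)C)CC[C@@H]2C | intermediate
9 | 3-methylbutanal (isovaleraldehyde) | CC(C)CC=O | starting material
10 | 2,4,6-trihydroxybenzene-1,3-dicarbaldehyde (2,4-diformylphloroglucinol) | O=Cc1c(O)cc(O)c(C=O)c1O | starting material
11 | ortho-quinone methide, 2,4-dihydroxy-5-(3-methylbutylidene)-6-oxocyclohexa-1,3-diene-1,3-dicarbaldehyde | CC(C)CC=C1C(=O)C(C=O)=C(O)C(C=O)=C1O | intermediate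
12 | 2-(phenylsulfanyl) analogue of 13: 6,8-diformyl-5,7-dihydroxy-4-isobutyl-3-methylchroman whose C2 (bearing SPh on the face of the angular methyl) and C3 are C1 and C2 of the spiro[4.5]dec-6-ene unit; all other centres as in 13 | CC(C)C[C@H]1c2c(O)c(C=O)c(O)c(C=O)c2O[C@@]2(Sc3ccccc3)[C@]1(C)CC[C@@]21C=C(C(C)C)CC[C@@H]1C | intermediate
13 | target: 6,8-diformyl-5,7-dihydroxy-4-isobutyl-3-methylchroman cis-fused at C2–C3 to the cyclopentane of a 7-isopropyl-10-methylspiro[4.5]dec-6-ene (chroman C4 R, C3 R, C2 S; spiro carbon R; CHMe carbon S) | CC(C)C[C@H]1c2c(O)c(C=O)c(O)c(C=O)c2O[C@H]2[C@]1(C)CC[C@@]21C=C(C(C)C)CC[C@@H]1C | target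

Total step count: 8. Longest linear sequence: 8 steps (1 → 13).

Steps most likely to fail

Step 7. The water released by the condensation and the acidic phenol may hydrolyse the vinyl sulfide before the hindered tetrasubstituted alkene is captured, the methide may be consumed by a second molecule of 10, or facial selectivity on the cyclopentene may be poor. The fallback separates the two events and sets out from 10. Compounds 10, 9 and morpholine (EtOH, 23 °C) should give the Mannich base 2,4,6-trihydroxy-5-[3-methyl-1-(morpholin-4-yl)butyl]benzene-1,3-dicarbaldehyde F1, which is isolated and heated with 8 in dry toluene at 100 °C. Loss of morpholine releases 11 without water or added acid, and the cycloaddition comes back to the route at 12.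

Step 2. Methoxide may reopen the non-enolisable 1,3-diketone by retro-Claisen cleavage, or enolisation on the isopropyl side may stall the closure. The fallback sets out from 3 and changes to an acid-mediated closure through the enol. Saponification (LiOH, THF/H2O) should give the keto acid 2-methyl-4-[(1R,3R,6S)-6-methyl-2-oxo-3-(propan-2-yl)cyclohexyl]butanoic acid F2, and polyphosphoric acid in AcOH at 80 °C should acylate the more substituted enol. The sequence comes back to the route at 4.

Step 5. The C7–H, flanked by the isopropyl group and a ketone next to a quaternary carbon, may not be deprotonated, or the amide base may attack the carbonyl instead. The fallback sets out from 6 and replaces enolisation by reduction and elimination. LiAlH4 (THF, 0 °C) should give the alcohol (5R,10S)-2,10-dimethyl-1-(phenylsulfanyl)-7-(propan-2-yl)spiro[4.5]dec-1-en-6-ol F3, which is dehydrated by syn-elimination with methyl N-(triethylammoniumsulfonyl)carbamate (Burgess reagent, benzene, 50 °C) or by xanthate pyrolysis. Since C5 has no hydrogen, only the C6=C7 alkene can form, and the sequence comes back to the route at 8, bypassing 7.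

Further compounds
F1 | step 7 | 2,4,6-trihydroxy-5-[3-methyl-1-(morpholin-4-yl)butyl]benzene-1,3-dicarbaldehyde (racemic) | CC(C)CC(N1CCOCC1)c1c(O)c(C=O)c(O)c(C=O)c1O
F2 | step 2 | 2-methyl-4-[(1R,3R,6S)-6-methyl-2-oxo-3-(propan-2-yl)cyclohexyl]butanoic acid | OC(=O)C(C)CC[C@H]1C(=O)[C@@H](C(C)C)CC[C@@H]1C
F3 | step 5 | (5R,10S)-2,10-dimethyl-1-(phenylsulfanyl)-7-(propan-2-yl)spiro[4.5]dec-1-en-6-ol (epimers at C6 and C7) | CC1=C(Sc3ccccc3)[C@@]2(CC1)C(O)C(C(C)C)CC[C@@H]2C
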